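**Plan**

1. Retrosynthesis: the target comes from a methyl benzoate with ring B held as a bis(pivalate), which one hydride step unmasks. Before that the C3–Br bond of ring A is cut (late electrophilic bromination). Ring A is then cut at C2–C3 and C6–C1 into an arylbutynoate and 2,3-bis(trimethylsilyloxy)buta-1,3-diene, and the ynoate at its CH2–C(sp) bond into a ring B benzyl bromide and methyl propiolate.
2. Enabling feature: in ring A, C1 (CH2OH) and C2 (benzyl bridge) carry the two carbon substituents side by side, and C4 and C5 carry the two oxygens on the opposite edge, with C3 and C6 between them. This is the pattern left when an alkyne (C1, C2) adds to a 2,3-dioxygenated butadiene (C3 to C6).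
3. Forward: ring B is taken from 5-bromovanillin (bromination, demethylation, pivaloylation, reduction, benzylic bromide). The chain is joined by copper-catalysed coupling with methyl propiolate. Ring A is closed by the [4+2] cycloaddition, aromatised with DDQ, brominated at C3 and unmasked with iBu2AlH.
4. Stereochemistry: the target has no stereocentre. Only regiochemistry must be controlled: the symmetrical diene removes the question in the cycloaddition, and the phenol para to the ester steers bromine to C3.

Key step: step 8

Remark on the chemistry: ring A is numbered C1 (CH2OH), C2 (benzyl), C3 (Br), C4 and C5 (OH), C6 (H). Ring B is carried as its bis(pivalate) from step 3 on, so that the final hydride step frees all four phenols and ring B stays inert to bromine.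

**Route**

Step 1
Reactants: 1 5-bromovanillin
Product: 2 2,3-dibromo-4-hydroxy-5-methoxybenzaldehyde (5,6-dibromovanillin)
Conditions: Br2 (1.1 equiv), Fe powder (cat.), NaOAc, AcOH, rt to 60 °C
Reagents that add atoms: bromine, BrBr
Why: Electrophilic aromatic bromination, with FeBr3 formed in the flask as activator, should take place at the one open position para to the methoxy group, which gives the 2,3-dibromo pattern of ring B.

Step 2
Reactants: 2 2,3-dibromo-4-hydroxy-5-methoxybenzaldehyde
Product: 3 2,3-dibromo-4,5-dihydroxybenzaldehyde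
Conditions: BBr3 (2.5 equiv), CH2Cl2, −78 °C to rt; aq. work-up
Reagents that add atoms: none
Why: Lewis acid ether cleavage (boron binds the ether oxygen, bromide removes the methyl group by SN2) should free the catechol while the aromatic aldehyde survives.

Step 3
Reactants: 3 2,3-dibromo-4,5-dihydroxybenzaldehyde
Product: 4 2,3-dibromo-4,5-bis(pivaloyloxy)benzaldehyde
Conditions: tBuCOCl (2.4 equiv), Et3N, DMAP (cat.), CH2Cl2, 0 °C to rt
Reagents that add atoms: pivaloyl chloride, CC(C)(C)C(=O)Cl
Why: DMAP-catalysed O-acylation of both phenols should install hindered esters that tolerate borohydride, PBr3, carbonate, heat, DDQ and bromine, and that a hydride reagent removes at the end.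

Step 4
Reactants: 4 2,3-dibromo-4,5-bis(pivaloyloxy)benzaldehyde
Product: 5 [2,3-dibromo-4,5-bis(pivaloyloxy)phenyl]methanol
Conditions: NaBH4, THF/MeOH, 0 °C
Reagents that add atoms: none
Why: Borohydride 1,2-reduction of the aldehyde should be much faster than attack on the hindered aryl pivalates at 0 °C.

Step 5
Reactants: 5 [2,3-dibromo-4,5-bis(pivaloyloxy)phenyl]methanol
Product: 6 2,3-dibromo-4,5-bis(pivaloyloxy)benzyl bromide
Conditions: PBr3, CH2Cl2, 0 °C
Reagents that add atoms: phosphorus tribromide, BrP(Br)Br
Why: Activation of the primary benzylic alcohol as a phosphite and SN2 displacement by bromide should give the benzylic bromide without touching the esters.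

Step 6
Reactants: 6 2,3-dibromo-4,5-bis(pivaloyloxy)benzyl bromide; 7 methyl propiolate
Product: 8 methyl 4-[2,3-dibromo-4,5-bis(pivaloyloxy)phenyl]but-2-ynoate
Conditions: CuI (20 mol %), K2CO3, nBu4NI (cat.), MeCN, 40 °C
Reagents that add atoms: none
Why: Copper-catalysed sp–sp3 coupling of a terminal alkyne with a benzylic halide (copper acetylide of the acidic propiolate C–H, benzylic iodide formed by Finkelstein exchange) should form the CH2–C(sp) bond, and mild carbonate at 40 °C should keep the new propargylic CH2 from shifting to the allene.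

Step 7
Reactants: 9 butane-2,3-dione
Product: 10 2,3-bis(trimethylsilyloxy)buta-1,3-diene
Conditions: Me3SiOTf (2.2 equiv), Et3N, Et2O, 0 °C to rt; distil
Reagents that add atoms: trimethylsilyl trifluoromethanesulfonate, C[Si](C)(C)OS(=O)(=O)C(F)(F)F
Why: Twofold soft enolisation and O-silylation of the 1,2-diketone should give the bis(silyl enol ether) diene, which is distilled and used fresh.

Step 8
Reactants: 8 methyl 4-[2,3-dibromo-4,5-bis(pivaloyloxy)phenyl]but-2-ynoate; 10 2,3-bis(trimethylsilyloxy)buta-1,3-diene
Product: 11 methyl 2-[2,3-dibromo-4,5-bis(pivaloyloxy)benzyl]-4,5-bis(trimethylsilyloxy)cyclohexa-1,4-diene-1-carboxylate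
Conditions: 10 (3 equiv), BHT (cat.), PhMe, 150 °C, sealed tube
Reagents that add atoms: none
Why: A concerted, suprafacial [4+2] cycloaddition of normal electron demand joins the two termini of the electron-rich s-cis diene 10 to the two sp carbons of the ester-activated triple bond of 8, forming C2–C3 and C6–C1 together. The closest known reaction type is the Diels–Alder reaction of 2,3-bis(trimethylsilyloxy)buta-1,3-diene with acetylenic esters, whose adducts are oxidised to catechols. Ring A closes as a six-membered carbocycle by intermolecular cycloaddition, both ring bonds being made in the same step, and appears as the cyclohexa-1,4-diene. No stereocentre is created. The twofold symmetry of the diene removes any regiochemical question and only the conjugated triple bond of 8 is electron-poor enough to react; the step needs neutral, base-free heating with excess diene so that the propargylic CH2 does not shift to the allenoate and the silyl enol ethers are not hydrolysed.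

Step 9
Reactants: 11 methyl 2-[2,3-dibromo-4,5-bis(pivaloyloxy)benzyl]-4,5-bis(trimethylsilyloxy)cyclohexa-1,4-diene-1-carboxylate (used crude after removal of volatiles)
Product: 13 methyl 2-[2,3-dibromo-4,5-bis(pivaloyloxy)benzyl]-4,5-dihydroxybenzoate, via aromatic bis(trimethylsilyl) ether 12 (not isolated)
Conditions: DDQ (1.0 equiv), PhMe, 0 °C to rt, filter; then MeOH, PPTS (cat.), rt
Reagents that add atoms: none
Why: DDQ dehydrogenation of a cyclohexa-1,4-diene (hydride abstraction from a doubly allylic ring CH2, then proton loss) should aromatise ring A, and methanolysis of the aryl silyl ethers after the quinone has been consumed should free the catechol without oxidising it and without touching the pivalates.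

Step 10
Reactants: 13 methyl 2-[2,3-dibromo-4,5-bis(pivaloyloxy)benzyl]-4,5-dihydroxybenzoate
Product: 14 methyl 3-bromo-2-[2,3-dibromo-4,5-bis(pivaloyloxy)benzyl]-4,5-dihydroxybenzoate
Conditions: Br2 (1.0 equiv), NaOAc, AcOH, rt
Reagents that add atoms: bromine, BrBr
Why: Electrophilic aromatic bromination should enter C3, which is ortho to the C4 hydroxyl, meta to the ester and next to the activating benzyl group (the orientation seen with vanillin and protocatechuic esters), while C6 is deactivated by the ortho ester and ring B by two acyloxy groups and two bromines.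

Step 11
Reactants: 14 methyl 3-bromo-2-[2,3-dibromo-4,5-bis(pivaloyloxy)benzyl]-4,5-dihydroxybenzoate
Product: 15 3-bromo-4-(2,3-dibromo-4,5-dihydroxybenzyl)-5-(hydroxymethyl)benzene-1,2-diol (target)
Conditions: iBu2AlH (10 equiv), THF/CH2Cl2, −78 to 0 °C; aq. potassium sodium tartrate, then 1 M HCl
Reagents that add atoms: none
Why: Excess aluminium hydride should reduce the methyl ester to the primary alcohol and cleave both aryl pivalates reductively in one operation, the aryl bromides being inert at or below 0 °C and no benzylic leaving group being generated.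

**Compound list**

1 | 5-bromovanillin (3-bromo-4-hydroxy-5-methoxybenzaldehyde) | O=Cc1cc(Br)c(O)c(OC)c1 | starting material
2 | 2,3-dibromo-4-hydroxy-5-methoxybenzaldehyde | O=Cc1cc(OC)c(O)c(Br)c1Br | intermediate
3 | 2,3-dibromo-4,5-dihydroxybenzaldehyde | O=Cc1cc(O)c(O)c(Br)c1Br | intermediate
4 | 2,3-dibromo-4,5-bis(pivaloyloxy)benzaldehyde | O=Cc1cc(OC(=O)C(C)(C)C)c(OC(=O)C(C)(C)C)c(Br)c1Br | intermediate
5 | [2,3-dibromo-4,5-bis(pivaloyloxy)phenyl]methanol | OCc1cc(OC(=O)C(C)(C)C)c(OC(=O)C(C)(C)C)c(Br)c1Br | intermediate
6 | 2,3-dibromo-4,5-bis(pivaloyloxy)benzyl bromide | BrCc1cc(OC(=O)C(C)(C)C)c(OC(=O)C(C)(C)C)c(Br)c1Br | intermediate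
7 | methyl propiolate | C#CC(=O)OC | starting material
8 | methyl 4-[2,3-dibromo-4,5-bis(pivaloyloxy)phenyl]but-2-ynoate | COC(=O)C#CCc1cc(OC(=O)C(C)(C)C)c(OC(=O)C(C)(C)C)c(Br)c1Br | intermediate
9 | butane-2,3-dione | CC(=O)C(C)=O | starting material
10 | 2,3-bis(trimethylsilyloxy)buta-1,3-diene | C=C(O[Si](C)(C)C)C(=C)O[Si](C)(C)C | intermediate
11 | methyl 2-[2,3-dibromo-4,5-bis(pivaloyloxy)benzyl]-4,5-bis(trimethylsilyloxy)cyclohexa-1,4-diene-1-carboxylate | COC(=O)C1=C(Cc2cc(OC(=O)C(C)(C)C)c(OC(=O)C(C)(C)C)c(Br)c2Br)CC(O[Si](C)(C)C)=C(O[Si](C)(C)C)C1 | intermediate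
12 | methyl 2-[2,3-dibromo-4,5-bis(pivaloyloxy)benzyl]-4,5-bis(trimethylsilyloxy)benzoate | COC(=O)c1cc(O[Si](C)(C)C)c(O[Si](C)(C)C)cc1Cc1cc(OC(=O)C(C)(C)C)c(OC(=O)C(C)(C)C)c(Br)c1Br | intermediate (not isolated)
13 | methyl 2-[2,3-dibromo-4,5-bis(pivaloyloxy)benzyl]-4,5-dihydroxybenzoate | COC(=O)c1cc(O)c(O)cc1Cc1cc(OC(=O)C(C)(C)C)c(OC(=O)C(C)(C)C)c(Br)c1Br | intermediate
14 | methyl 3-bromo-2-[2,3-dibromo-4,5-bis(pivaloyloxy)benzyl]-4,5-dihydroxybenzoate | COC(=O)c1cc(O)c(O)c(Br)c1Cc1cc(OC(=O)C(C)(C)C)c(OC(=O)C(C)(C)C)c(Br)c1Br | intermediate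
15 | 3-bromo-4-(2,3-dibromo-4,5-dihydroxybenzyl)-5-(hydroxymethyl)benzene-1,2-diol | OCc1cc(O)c(O)c(Br)c1Cc1cc(O)c(O)c(Br)c1Br | target

**Count and risks**

Total step count: 11. Longest linear sequence: 10 steps (steps 1 to 6 and 8 to 11, from 5-bromovanillin); step 7 is a one-step branch.

Steps most likely to fail:

Step 8. The triple bond carries only one activating group and a β-alkyl substituent, so cycloaddition may be slower than desilylation or oligomerisation of the diene at 150 °C, and the propargylic CH2 may shift to the allene during heating. The fallback makes the allene on purpose and uses its conjugated double bond as the dienophile. Setting out from 8, a catalytic amount of Et3N in MeCN at room temperature should isomerise the ynoate to racemic methyl 4-[2,3-dibromo-4,5-bis(pivaloyloxy)phenyl]buta-2,3-dienoate F1. Its α,β-double bond is a better dienophile than the alkyne and should add diene 10 in toluene at about 110 °C to give methyl 2-{[2,3-dibromo-4,5-bis(pivaloyloxy)phenyl]methylidene}-4,5-bis(trimethylsilyloxy)cyclohex-4-ene-1-carboxylate F2 (racemic, alkene geometry immaterial), in which the same two ring bonds have been formed. DDQ followed by MeOH/PPTS, as in step 9, should remove two hydrogens while the exocyclic double bond moves into the ring on aromatisation, and the route is rejoined at 13.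

Step 10. Bromine may also enter C6, add twice, or oxidise the free catechol to the ortho-quinone, so that site selectivity or material is lost. The fallback leaves only the C4 hydroxyl free before bromination. Setting out from 13, Ac2O/pyridine should give methyl 4,5-diacetoxy-2-[2,3-dibromo-4,5-bis(pivaloyloxy)benzyl]benzoate F3. NH4OAc in aqueous MeOH should remove selectively the acetate para to the ester (the more electrophilic aryl ester with the better phenoxide leaving group) to give methyl 5-acetoxy-2-[2,3-dibromo-4,5-bis(pivaloyloxy)benzyl]-4-hydroxybenzoate F4. Br2/NaOAc in AcOH can then enter only ortho to the single free phenol, giving methyl 5-acetoxy-3-bromo-2-[2,3-dibromo-4,5-bis(pivaloyloxy)benzyl]-4-hydroxybenzoate F5. The iBu2AlH conditions of step 11 should remove the acetate together with the pivalates and reduce the ester, so the route is rejoined at 15.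

Step 11. Tight binding of aluminium to two catechols may stall the reduction or hamper isolation, the pivalate beside bromine may be cleaved only slowly, and a para-aluminoxy benzylic alkoxide may lose oxygen through a quinone methide and be over-reduced. The fallback separates deacylation from reduction and reduces with all phenols silylated. Setting out from 14, K2CO3 in degassed MeOH should cleave both pivalates to give methyl 3-bromo-2-(2,3-dibromo-4,5-dihydroxybenzyl)-4,5-dihydroxybenzoate F6. tBuMe2SiCl/imidazole in DMF should give methyl 3-bromo-4,5-bis(tert-butyldimethylsilyloxy)-2-[2,3-dibromo-4,5-bis(tert-butyldimethylsilyloxy)benzyl]benzoate F7. iBu2AlH (2.5 equiv, CH2Cl2, −78 °C) should then give {3-bromo-4,5-bis(tert-butyldimethylsilyloxy)-2-[2,3-dibromo-4,5-bis(tert-butyldimethylsilyloxy)benzyl]phenyl}methanol F8. nBu4NF buffered with AcOH in THF at 0 °C should remove the four silyl groups, and the route is rejoined at 15.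

**Further compounds**

F1 | step 8 | methyl 4-[2,3-dibromo-4,5-bis(pivaloyloxy)phenyl]buta-2,3-dienoate (racemic) | COC(=O)C=C=Cc1cc(OC(=O)C(C)(C)C)c(OC(=O)C(C)(C)C)c(Br)c1Br
F2 | step 8 | methyl 2-{[2,3-dibromo-4,5-bis(pivaloyloxy)phenyl]methylidene}-4,5-bis(trimethylsilyloxy)cyclohex-4-ene-1-carboxylate (racemic, alkene geometry not defined) | COC(=O)C1CC(O[Si](C)(C)C)=C(O[Si](C)(C)C)CC1=Cc1cc(OC(=O)C(C)(C)C)c(OC(=O)C(C)(C)C)c(Br)c1Br
F3 | step 10 | methyl 4,5-diacetoxy-2-[2,3-dibromo-4,5-bis(pivaloyloxy)benzyl]benzoate | COC(=O)c1cc(OC(C)=O)c(OC(C)=O)cc1Cc1cc(OC(=O)C(C)(C)C)c(OC(=O)C(C)(C)C)c(Br)c1Br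
F4 | step 10 | methyl 5-acetoxy-2-[2,3-dibromo-4,5-bis(pivaloyloxy)benzyl]-4-hydroxybenzoate | COC(=O)c1cc(OC(C)=O)c(O)cc1Cc1cc(OC(=O)C(C)(C)C)c(OC(=O)C(C)(C)C)c(Br)c1Br
F5 | step 10 | methyl 5-acetoxy-3-bromo-2-[2,3-dibromo-4,5-bis(pivaloyloxy)benzyl]-4-hydroxybenzoate | COC(=O)c1cc(OC(C)=O)c(O)c(Br)c1Cc1cc(OC(=O)C(C)(C)C)c(OC(=O)C(C)(C)C)c(Br)c1Br
F6 | step 11 | methyl 3-bromo-2-(2,3-dibromo-4,5-dihydroxybenzyl)-4,5-dihydroxybenzoate | COC(=O)c1cc(O)c(O)c(Br)c1Cc1cc(O)c(O)c(Br)c1Br
F7 | step 11 | methyl 3-bromo-4,5-bis(tert-butyldimethylsilyloxy)-2-[2,3-dibromo-4,5-bis(tert-butyldimethylsilyloxy)benzyl]benzoate | COC(=O)c1cc(O[Si](C)(C)C(C)(C)C)c(O[Si](C)(C)C(C)(C)C)c(Br)c1Cc1cc(O[Si](C)(C)C(C)(C)C)c(O[Si](C)(C)C(C)(C)C)c(Br)c1Br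
F8 | step 11 | {3-bromo-4,5-bis(tert-butyldimethylsilyloxy)-2-[2,3-dibromo-4,5-bis(tert-butyldimethylsilyloxy)benzyl]phenyl}methanol | OCc1cc(O[Si](C)(C)C(C)(C)C)c(O[Si](C)(C)C(C)(C)C)c(Br)c1Cc1cc(O[Si](C)(C)C(C)(C)C)c(O[Si](C)(C)C(C)(C)C)c(Br)c1Br
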